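**Assumption:** the SMILES is read literally as (5S,6R,7S,8S), meaning 5-OH/6-OH trans, 6-OH/7-OH trans and 7-OH/8-OAr cis. Below, α is the face of the 5-OH and β is the opposite face.

**Retrosynthetic overview**
- The C8–OAr bond is cut last: SN2 with inversion joins an 8β-bromo, tris-silylated tetrahydrochromone to 6-hydroxy-7-methoxy-2-(2-phenylethyl)chromone.
- Both 4-pyranone rings come from one spiro 3(2H)-furanone by a 1,2-acyl-shift ring expansion. The tetrahydro half uses an oxirane-triggered, desymmetrising version; the aromatic half uses the dienone–phenol version.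
- The meso bis-epoxide comes from the spiro-dienone by 1,2-reduction, silylation and double epoxidation. The methoxy-dienone comes from the same spiro-dienone by mono-epoxidation and methanolysis.
- The spiro-dienone comes from p-benzoquinone and 5-phenylpent-1-yn-3-ol, which is made from iodobenzene, allyl alcohol and ethynylmagnesium bromide.
- Ring order: carbocycle (from the quinone), then spiro-furanone, then pyranone by ring expansion. The quaternary spiro carbon blocks aromatisation until the stereocentres are in place.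

**Step 1**
Reactants: 1 iodobenzene; 2 prop-2-en-1-ol (allyl alcohol)
Product: 3 3-phenylpropanal
Conditions: Pd(OAc)2 (2 mol %), NaHCO3, Bu4NCl, DMF, 40 °C
Reagents that add atoms: none
Why: Jeffery-type Heck arylation of an allylic alcohol, in which carbopalladation, β-hydride elimination toward the carbinol and tautomerisation give the saturated aldehyde directly, with no stereocentre.

**Step 2**
Reactants: 3 3-phenylpropanal; 4 ethynylmagnesium bromide
Product: 5 (±)-5-phenylpent-1-yn-3-ol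
Conditions: THF, 0 °C; 1 M HCl quench
Reagents that add atoms: none
Why: Grignard 1,2-addition of an acetylide to an aldehyde; the racemic carbinol centre is erased by oxidation in step 4.

**Step 3**
Reactants: 5 (±)-5-phenylpent-1-yn-3-ol; 6 1,4-benzoquinone
Product: 8 (±)-4-hydroxy-4-(3-hydroxy-5-phenylpent-1-yn-1-yl)cyclohexa-2,5-dien-1-one, via dilithio alkynol 7 (not isolated)
Conditions: n-BuLi (2.1 equiv), THF, −78 → 0 °C; cannulate into 6 (1.4 equiv), THF, −78 °C; AcOH quench
Reagents that add atoms: none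
Why: 1,2-addition of a lithium acetylide to one quinone carbonyl (p-quinol synthesis); inverse addition to excess quinone at low temperature suppresses double addition and electron transfer.

**Step 4**
Reactants: 8 (±)-4-hydroxy-4-(3-hydroxy-5-phenylpent-1-yn-1-yl)cyclohexa-2,5-dien-1-one
Product: 10 2-(2-phenylethyl)-1-oxaspiro[4.5]deca-2,6,9-triene-4,8-dione, via quinol ynone 9 (not isolated)
Conditions: MnO2, CH2Cl2, rt; filter; (4-CF3C6H4)3PAuCl/AgOTf (5 mol % each), CH2Cl2–toluene, rt
Reagents that add atoms: none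
Why: MnO2 oxidises only the secondary propargylic alcohol, and the known gold-catalysed cycloisomerisation of γ-hydroxy-alkynones then closes the 3(2H)-furanone, which makes the achiral spiro quaternary carbon.

**Step 5**
Reactants: 10 2-(2-phenylethyl)-1-oxaspiro[4.5]deca-2,6,9-triene-4,8-dione
Product: 11 trans-8-hydroxy-2-(2-phenylethyl)-1-oxaspiro[4.5]deca-2,6,9-trien-4-one (8-OH on the face opposite to O1; achiral)
Conditions: NaBH4, CeCl3·7H2O, MeOH, −78 °C
Reagents that add atoms: none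
Why: Luche 1,2-reduction takes the cross-conjugated ketone in preference to the vinylogous-ester carbonyl, and hydride should approach syn to the C5–O1 bond (dipole control, as seen for 4-alkoxy-4-substituted cyclohexadienones), placing the OH trans to O1; the minor cis isomer is removed after step 6.

**Step 6**
Reactants: 11 trans-8-hydroxy-2-(2-phenylethyl)-1-oxaspiro[4.5]deca-2,6,9-trien-4-one
Product: 12 trans-2-(2-phenylethyl)-8-(triethylsilyloxy)-1-oxaspiro[4.5]deca-2,6,9-trien-4-one
Conditions: TESCl, imidazole, CH2Cl2, 0 °C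
Reagents that add atoms: chlorotriethylsilane (TESCl) CC[Si](Cl)(CC)CC
Why: Standard silylation that removes the OH directing effect, adds bulk on the β face and gives a non-participating group next to the future oxiranes.

**Step 7**
Reactants: 12 trans-2-(2-phenylethyl)-8-(triethylsilyloxy)-1-oxaspiro[4.5]deca-2,6,9-trien-4-one
Product: 13 meso-6,7:9,10-diepoxy-2-(2-phenylethyl)-8-(triethylsilyloxy)-1-oxaspiro[4.5]dec-2-en-4-one (both oxirane O syn to O1, anti to OTES and to C4)
Conditions: mCPBA (3.5 equiv), CH2Cl2/aq. pH 8 phosphate buffer, rt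
Reagents that add atoms: 3-chloroperoxybenzoic acid (mCPBA) OOC(=O)c1cccc(Cl)c1
Why: Double Prilezhaev epoxidation from the α face, which carries only O1 and H-8 while the β face carries the acyl carbon C4 and OTES; the push–pull furanone alkene is inert to peracid.

**Step 8**
Reactants: 13 meso-6,7:9,10-diepoxy-2-(2-phenylethyl)-8-(triethylsilyloxy)-1-oxaspiro[4.5]dec-2-en-4-one
Product: 14 (5S,6R,7R,8S)-7,8-epoxy-5-hydroxy-2-(2-phenylethyl)-6-(triethylsilyloxy)-5,6,7,8-tetrahydro-4H-chromen-4-one (5α-OH, 6β-OTES, 7α,8α-oxirane)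
Conditions: (R)-3,3'-bis(2,4,6-triisopropylphenyl)-1,1'-binaphthyl-2,2'-diyl N-triflylphosphoramide (5 mol %), toluene, 4 Å MS, −40 °C
Reagents that add atoms: none
Why: Proposed new method: the chiral Brønsted acid hydrogen-bonds one of the two enantiotopic oxiranes of meso-13; heterolysis of its C6–O bond (the carbon next to the spiro centre) is concerted with antiperiplanar 1,2-migration of the furanone acyl carbon C4 from C5 to C6 (the oxiranes are syn to O1, hence anti to C4); the O1-stabilised oxocarbenium ion then loses the doubly activated C6–H to the phosphoramide anion, so the five-membered furanone becomes the six-membered 4-pyranone while the untouched C7–O bond becomes the 5S carbinol; this single event forms C4–C4a, forms the heterocycle and fixes the absolute configuration of all four oxygenated carbons, driven by oxirane strain release and pyranone conjugation, and the second oxirane survives because no migrating group or donor flanks it any longer; the closest known reaction types are the semipinacol rearrangement of 2,3-epoxy alcohols and ethers, the Lewis-acid 1,2-acyl shift of α,β-epoxy ketones, the acid rearrangement of spiro-coumaranone dienones to xanthones and chiral-phosphoric-acid desymmetrisation of meso-epoxides; the antipodal catalyst is used if the sense of induction is reversed.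

**Step 9**
Reactants: 14 (5S,6R,7R,8S)-7,8-epoxy-5-hydroxy-2-(2-phenylethyl)-6-(triethylsilyloxy)-5,6,7,8-tetrahydro-4H-chromen-4-one
Product: 15 (5S,6R,7S,8R)-8-bromo-2-(2-phenylethyl)-5,6,7-tris(triethylsilyloxy)-5,6,7,8-tetrahydro-4H-chromen-4-one (8β-Br)
Conditions: TESOTf (2.4 equiv), Bu4NBr (1.3 equiv), 2,6-lutidine (1.2 equiv), CH2Cl2, −78 → −30 °C
Reagents that add atoms: triethylsilyl triflate CC[Si](CC)(CC)OS(=O)(=O)C(F)(F)F; tetrabutylammonium bromide CCCC[N+](CCCC)(CCCC)CCCC.[Br-]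
Why: Silyl-activated SN2 opening of the oxirane by bromide (halosilane-type halohydrin ether formation) occurs at C8, which is flanked by the planar electron-poor pyranone, whereas C7 is shielded on the β face by 6β-OTES; this gives trans 8β-Br/7α-OTES, and the 5-OH is silylated in the same operation.

**Step 10**
Reactants: 10 2-(2-phenylethyl)-1-oxaspiro[4.5]deca-2,6,9-triene-4,8-dione
Product: 16 (±)-6,7-epoxy-2-(2-phenylethyl)-1-oxaspiro[4.5]deca-2,9-diene-4,8-dione
Conditions: t-BuOOH (1.05 equiv, decane), DBU, CH2Cl2, 0 °C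
Reagents that add atoms: tert-butyl hydroperoxide CC(C)(C)OO
Why: Weitz–Scheffer nucleophilic epoxidation attacks only the electron-poor dienone and is stopped at the mono-epoxide by stoichiometry; its stereocentres are destroyed in step 11.

**Step 11**
Reactants: 16 (±)-6,7-epoxy-2-(2-phenylethyl)-1-oxaspiro[4.5]deca-2,9-diene-4,8-dione
Product: 18 6-hydroxy-7-methoxy-2-(2-phenylethyl)-4H-chromen-4-one, via methoxy spirodienone 17 (not isolated)
Conditions: NaOMe (0.2 equiv), MeOH, 0 °C → rt; evaporate; TFA–CH2Cl2 1:1, rt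
Reagents that add atoms: methanol CO
Why: Methoxide opens the α,β-epoxy ketone at the α-carbon and E1cB dehydration gives the 2-methoxy-dienone (classical 2-alkoxy-enone synthesis); the dienone–phenol rearrangement then moves the acyl carbon from C5 to the unsubstituted C10, through a σ-complex stabilised by O1 and the para OMe and free of peri crowding, which expands the furanone to the chromone.

**Step 12**
Reactants: 15 (5S,6R,7S,8R)-8-bromo-2-(2-phenylethyl)-5,6,7-tris(triethylsilyloxy)-5,6,7,8-tetrahydro-4H-chromen-4-one; 18 6-hydroxy-7-methoxy-2-(2-phenylethyl)-4H-chromen-4-one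
Product: 19 7-methoxy-2-(2-phenylethyl)-6-{[(5S,6R,7R,8S)-4-oxo-2-(2-phenylethyl)-5,6,7-tris(triethylsilyloxy)-5,6,7,8-tetrahydro-4H-chromen-8-yl]oxy}-4H-chromen-4-one
Conditions: Cs2CO3, DMF, 0 °C → rt
Reagents that add atoms: none
Why: Williamson SN2 at the vinylogous α-halo-carbonyl position C8 inverts 8β-Br to 8α-OAr (cis to 7α-O); silyl ethers cannot participate, cannot close an oxirane and are poor E1cB leaving groups, and no H is antiperiplanar to Br for E2.

**Step 13**
Reactants: 19 7-methoxy-2-(2-phenylethyl)-6-{[(5S,6R,7R,8S)-4-oxo-2-(2-phenylethyl)-5,6,7-tris(triethylsilyloxy)-5,6,7,8-tetrahydro-4H-chromen-8-yl]oxy}-4H-chromen-4-one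
Product: 20 6-{[(5S,6R,7S,8S)-5,6,7-trihydroxy-4-oxo-2-(2-phenylethyl)-5,6,7,8-tetrahydro-4H-chromen-8-yl]oxy}-7-methoxy-2-(2-phenylethyl)-4H-chromen-4-one (target)
Conditions: HF·pyridine, THF, 0 °C → rt
Reagents that add atoms: none
Why: Buffered fluoride desilylation removes the three TES groups without acid ionisation at C5 or base-induced elimination, and no stereocentre is touched.

**Compound list**
1 | iodobenzene | Ic1ccccc1 | starting material
2 | prop-2-en-1-ol | C=CCO | starting material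
3 | 3-phenylpropanal | O=CCCc1ccccc1 | intermediate
4 | ethynylmagnesium bromide | C#C[Mg]Br | starting material
5 | (±)-5-phenylpent-1-yn-3-ol | C#CC(O)CCc1ccccc1 | intermediate
6 | 1,4-benzoquinone | O=C1C=CC(=O)C=C1 | starting material
7 | dilithio derivative of 5 (lithium 1-lithio-5-phenylpent-1-yn-3-olate) | [Li]C#CC(O[Li])CCc1ccccc1 | intermediate
8 | (±)-4-hydroxy-4-(3-hydroxy-5-phenylpent-1-yn-1-yl)cyclohexa-2,5-dien-1-one | O=C1C=CC(O)(C#CC(O)CCc2ccccc2)C=C1 | intermediate
9 | 4-hydroxy-4-(3-oxo-5-phenylpent-1-yn-1-yl)cyclohexa-2,5-dien-1-one | O=C1C=CC(O)(C#CC(=O)CCc2ccccc2)C=C1 | intermediate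
10 | 2-(2-phenylethyl)-1-oxaspiro[4.5]deca-2,6,9-triene-4,8-dione | O=C1C=CC2(C=C1)OC(CCc1ccccc1)=CC2=O | intermediate
11 | trans-8-hydroxy-2-(2-phenylethyl)-1-oxaspiro[4.5]deca-2,6,9-trien-4-one | O=C1C=C(CCc2ccccc2)O[C@@]12C=C[C@@H](O)C=C2 | intermediate
12 | trans-2-(2-phenylethyl)-8-(triethylsilyloxy)-1-oxaspiro[4.5]deca-2,6,9-trien-4-one | O=C1C=C(CCc2ccccc2)O[C@@]12C=C[C@@H](O[Si](CC)(CC)CC)C=C2 | intermediate
13 | meso-6,7:9,10-diepoxy-2-(2-phenylethyl)-8-(triethylsilyloxy)-1-oxaspiro[4.5]dec-2-en-4-one (oxiranes syn to O1, OTES anti) | O=C1C=C(CCc2ccccc2)O[C@@]13[C@@H]4O[C@@H]4[C@@H](O[Si](CC)(CC)CC)[C@@H]4O[C@H]34 | intermediate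
14 | (5S,6R,7R,8S)-7,8-epoxy-5-hydroxy-2-(2-phenylethyl)-6-(triethylsilyloxy)-5,6,7,8-tetrahydro-4H-chromen-4-one | O1[C@@H]2c3oc(CCc4ccccc4)cc(=O)c3[C@H](O)[C@@H](O[Si](CC)(CC)CC)[C@H]12 | intermediate
15 | (5S,6R,7S,8R)-8-bromo-2-(2-phenylethyl)-5,6,7-tris(triethylsilyloxy)-5,6,7,8-tetrahydro-4H-chromen-4-one | Br[C@H]1c2oc(CCc3ccccc3)cc(=O)c2[C@H](O[Si](CC)(CC)CC)[C@@H](O[Si](CC)(CC)CC)[C@@H]1O[Si](CC)(CC)CC | intermediate
16 | (±)-6,7-epoxy-2-(2-phenylethyl)-1-oxaspiro[4.5]deca-2,9-diene-4,8-dione (oxirane syn to O1; racemic, one enantiomer drawn) | O=C1C=C(CCc2ccccc2)O[C@@]13[C@@H]4O[C@@H]4C(=O)C=C3 | intermediate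
17 | (±)-7-methoxy-2-(2-phenylethyl)-1-oxaspiro[4.5]deca-2,6,9-triene-4,8-dione (racemic) | COC1=CC2(C=CC1=O)OC(CCc1ccccc1)=CC2=O | intermediate
18 | 6-hydroxy-7-methoxy-2-(2-phenylethyl)-4H-chromen-4-one | COc1cc2oc(CCc3ccccc3)cc(=O)c2cc1O | intermediate
19 | 7-methoxy-2-(2-phenylethyl)-6-{[(5S,6R,7R,8S)-4-oxo-2-(2-phenylethyl)-5,6,7-tris(triethylsilyloxy)-5,6,7,8-tetrahydro-4H-chromen-8-yl]oxy}-4H-chromen-4-one | COc1cc2oc(CCc3ccccc3)cc(=O)c2cc1O[C@@H]1c2oc(CCc3ccccc3)cc(=O)c2[C@H](O[Si](CC)(CC)CC)[C@@H](O[Si](CC)(CC)CC)[C@@H]1O[Si](CC)(CC)CC | intermediate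
20 | 6-{[(5S,6R,7S,8S)-5,6,7-trihydroxy-4-oxo-2-(2-phenylethyl)-5,6,7,8-tetrahydro-4H-chromen-8-yl]oxy}-7-methoxy-2-(2-phenylethyl)-4H-chromen-4-one | COc1cc2oc(CCc3ccccc3)cc(=O)c2cc1O[C@@H]1c2oc(CCc3ccccc3)cc(=O)c2[C@H](O)[C@@H](O)[C@@H]1O | target

**Total step count:** 13. **Longest linear sequence:** 11 (steps 1–9, 12, 13).

**Three steps most likely to fail**

**Step 8 (proposed new ring expansion).** The risks are a Meinwald-type hydride shift, low enantioselectivity and product inhibition by the basic pyranone.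
- The fallback sets out from 10 and returns at 14. It uses only classical arene-dihydrodiol chemistry.
- TFA/CH2Cl2 (dienone–phenol rearrangement) converts 10 into 6-hydroxy-2-(2-phenylethyl)-4H-chromen-4-one F1.
- Teuber oxidation with (KSO3)2NO gives 2-(2-phenylethyl)-4H-chromene-4,5,6-trione F2.
- NaBH4 in EtOH under O2 (the standard o-quinone to trans-dihydrodiol reduction) gives the racemic trans-diol.
- Burkholderia cepacia lipase with vinyl acetate then removes the unwanted enantiomer as (5R,6R)-6-acetoxy-5-hydroxy-2-(2-phenylethyl)-5,6-dihydro-4H-chromen-4-one F4. This leaves (5S,6S)-5,6-dihydroxy-2-(2-phenylethyl)-5,6-dihydro-4H-chromen-4-one F3.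
- TESCl (1 equiv)/imidazole silylates the non-chelated, less hindered 6-OH to give (5S,6S)-5-hydroxy-2-(2-phenylethyl)-6-(triethylsilyloxy)-5,6-dihydro-4H-chromen-4-one F5.
- Dimethyldioxirane epoxidises the 7,8-alkene of F5 anti to the allylic 6β-OTES and delivers 14.

**Step 11 (methanolysis and dienone–phenol shift).** The risk is that methoxide attacks the acyl carbon of the 4-acyl-dienone and triggers deacylative aromatisation.
- The fallback sets out from 8 and returns at 17. It installs the methoxy group before any acyl group sits on the quaternary carbon.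
- H2O2/NaOH (hydroxyl-assisted Weitz–Scheffer epoxidation) gives 5-hydroxy-5-(3-hydroxy-5-phenylpent-1-yn-1-yl)-7-oxabicyclo[4.1.0]hept-3-en-2-one F6.
- NaOMe/MeOH gives 4-hydroxy-4-(3-hydroxy-5-phenylpent-1-yn-1-yl)-2-methoxycyclohexa-2,5-dien-1-one F7.
- MnO2 gives 4-hydroxy-2-methoxy-4-(3-oxo-5-phenylpent-1-yn-1-yl)cyclohexa-2,5-dien-1-one F8.
- The gold catalyst of step 4 closes F8 to 17, which is treated with TFA as in step 11.

**Step 12 (SN2 at a secondary carbon, syn to 7α-OTES).** The risks are slow substitution and elimination to aromatic products.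
- The fallback sets out from 14 and returns at 19. It replaces the basic Williamson reaction by a neutral Mitsunobu inversion.
- PhCO2H/PhCO2Cs in DMF opens the oxirane at C8 to give (5α,6β,7α,8β)-8-benzoyloxy-5,7-dihydroxy-2-(2-phenylethyl)-6-(triethylsilyloxy)-5,6,7,8-tetrahydro-4H-chromen-4-one F9.
- TESOTf/2,6-lutidine gives (5α,6β,7α,8β)-8-benzoyloxy-2-(2-phenylethyl)-5,6,7-tris(triethylsilyloxy)-5,6,7,8-tetrahydro-4H-chromen-4-one F10.
- K2CO3/MeOH at 0 °C gives (5α,6β,7α,8β)-8-hydroxy-2-(2-phenylethyl)-5,6,7-tris(triethylsilyloxy)-5,6,7,8-tetrahydro-4H-chromen-4-one F11.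
- Mitsunobu coupling of F11 with 18 (PPh3, DIAD, toluene, 0 °C) inverts C8 and gives 19.

**Further compounds**
F1 | step 8 | 6-hydroxy-2-(2-phenylethyl)-4H-chromen-4-one | O=c1cc(CCc2ccccc2)oc2ccc(O)cc12
F2 | step 8 | 2-(2-phenylethyl)-4H-chromene-4,5,6-trione | O=C1C=Cc2oc(CCc3ccccc3)cc(=O)c2C1=O
F3 | step 8 | (5S,6S)-5,6-dihydroxy-2-(2-phenylethyl)-5,6-dihydro-4H-chromen-4-one (formed racemic, then resolved) | O=c1cc(CCc2ccccc2)oc2c1[C@H](O)[C@@H](O)C=C2
F4 | step 8 | (5R,6R)-6-acetoxy-5-hydroxy-2-(2-phenylethyl)-5,6-dihydro-4H-chromen-4-one | O=c1cc(CCc2ccccc2)oc2c1[C@@H](O)[C@H](OC(C)=O)C=C2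
F5 | step 8 | (5S,6S)-5-hydroxy-2-(2-phenylethyl)-6-(triethylsilyloxy)-5,6-dihydro-4H-chromen-4-one | O=c1cc(CCc2ccccc2)oc2c1[C@H](O)[C@@H](O[Si](CC)(CC)CC)C=C2
F6 | step 11 | 5-hydroxy-5-(3-hydroxy-5-phenylpent-1-yn-1-yl)-7-oxabicyclo[4.1.0]hept-3-en-2-one (racemic diastereomer mixture) | O=C1C=CC(O)(C#CC(O)CCc2ccccc2)C2OC12
F7 | step 11 | 4-hydroxy-4-(3-hydroxy-5-phenylpent-1-yn-1-yl)-2-methoxycyclohexa-2,5-dien-1-one (racemic diastereomer mixture) | COC1=CC(O)(C#CC(O)CCc2ccccc2)C=CC1=O
F8 | step 11 | 4-hydroxy-2-methoxy-4-(3-oxo-5-phenylpent-1-yn-1-yl)cyclohexa-2,5-dien-1-one (racemic) | COC1=CC(O)(C#CC(=O)CCc2ccccc2)C=CC1=O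
F9 | step 12 | (5α,6β,7α,8β)-8-benzoyloxy-5,7-dihydroxy-2-(2-phenylethyl)-6-(triethylsilyloxy)-5,6,7,8-tetrahydro-4H-chromen-4-one | O=C(O[C@H]1c2oc(CCc3ccccc3)cc(=O)c2[C@H](O)[C@@H](O[Si](CC)(CC)CC)[C@@H]1O)c1ccccc1
F10 | step 12 | (5α,6β,7α,8β)-8-benzoyloxy-2-(2-phenylethyl)-5,6,7-tris(triethylsilyloxy)-5,6,7,8-tetrahydro-4H-chromen-4-one | O=C(O[C@H]1c2oc(CCc3ccccc3)cc(=O)c2[C@H](O[Si](CC)(CC)CC)[C@@H](O[Si](CC)(CC)CC)[C@@H]1O[Si](CC)(CC)CC)c1ccccc1
F11 | step 12 | (5α,6β,7α,8β)-8-hydroxy-2-(2-phenylethyl)-5,6,7-tris(triethylsilyloxy)-5,6,7,8-tetrahydro-4H-chromen-4-one | O[C@H]1c2oc(CCc3ccccc3)cc(=O)c2[C@H](O[Si](CC)(CC)CC)[C@@H](O[Si](CC)(CC)CC)[C@@H]1O[Si](CC)(CC)CC
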